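**Retrosynthetic overview**
- The depside is cut at its aryl C–O bond (carboxylate oxygen of the salicylate half to C4 of the benzoate half), giving a potassium salicylate and an aryl pinacol boronate that are joined by a copper-mediated oxidative C–O coupling. The acyl C–O bond is not used, because any activated form of this keto acid closes to an isocoumarin.
- The salicylate is stored as that isocoumarin (an enol lactone) and released by hydroxide in the coupling flask.
- The boronate comes from sterically controlled C–H borylation para to the ester of the benzoate half.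
- Both 2-oxoheptyl chains come from lateral lithiation of two bought o-toluate esters and acylation with one Weinreb amide.
- Rings: both benzene rings are bought; the only ring made is the pyranone ring of the isocoumarin (step 2), which is opened again in step 5.

Assumption: the target has no stereocentre and no stereogenic double bond, so it is achiral and no step needs stereocontrol; the two toluate esters and the Weinreb amide are taken as catalogue chemicals.

**Route**

Step 1
Reactants: 1 methyl 2,4-dimethoxy-6-methylbenzoate; 2 N-methoxy-N-methylhexanamide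
Product: 4 methyl 2,4-dimethoxy-6-(2-oxoheptyl)benzoate, via benzylic organolithium 3 (not isolated)
Conditions: LiN(iPr)2 (2.1 equiv, commercial solution), THF, −78 °C, 30 min; 2 (1.2 equiv), −78 → −30 °C; 1 M aq HCl
Reagents that add atoms: none
Why: Lateral (benzylic) lithiation of the o-toluate gives an ester-stabilised benzyl anion that is acylated once by the Weinreb amide through its stable chelated tetrahedral adduct (lateral lithiation/Weinreb ketone synthesis); no stereocentre is formed.

Step 2
Reactants: 4 methyl 2,4-dimethoxy-6-(2-oxoheptyl)benzoate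
Product: 6 8-hydroxy-6-methoxy-3-pentyl-1H-isochromen-1-one, via phenolic keto ester 5 (not isolated)
Conditions: BCl3 (2.5 equiv), CH2Cl2, −78 → 0 °C; MeOH quench, evaporate; TsOH·H2O (10 mol %), toluene, 4 Å MS, 100 °C
Reagents that add atoms: none
Why: BCl3 cleaves only the methyl ether ortho to the ester through a six-membered boron chelate (chelation-controlled demethylation), and acid-catalysed enol lactonisation with removal of methanol then closes the isocoumarin; no stereocentre is formed.

Step 3
Reactants: 7 methyl 2-methoxy-6-methylbenzoate; 2 N-methoxy-N-methylhexanamide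
Product: 9 methyl 2-methoxy-6-(2-oxoheptyl)benzoate, via benzylic organolithium 8 (not isolated)
Conditions: LiN(iPr)2 (2.1 equiv, commercial solution), THF, −78 °C, 30 min; 2 (1.2 equiv), −78 → −30 °C; 1 M aq HCl
Reagents that add atoms: none
Why: Same lateral lithiation/Weinreb ketone synthesis as in step 1, on a toluate whose only acidic site is the benzylic methyl group; no stereocentre is formed.

Step 4
Reactants: 9 methyl 2-methoxy-6-(2-oxoheptyl)benzoate
Product: 10 methyl 2-methoxy-6-(2-oxoheptyl)-4-(4,4,5,5-tetramethyl-1,3,2-dioxaborolan-2-yl)benzoate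
Conditions: [Ir(OMe)(cod)]2 (1.5 mol %), 4,4′-di-tert-butyl-2,2′-bipyridine (3 mol %), B2pin2 (1.0 equiv), THF, 60 °C
Reagents that add atoms: bis(pinacolato)diboron, CC1(C)OB(OC1(C)C)B1OC(C)(C)C(C)(C)O1
Why: Iridium-catalysed aromatic C–H borylation is sterically controlled, so of the three ring C–H bonds only the one flanked by two hydrogens (C4, para to the ester) reacts, and the conditions are neutral so the ketone and ester are left alone; no stereocentre is formed.

Step 5
Reactants: 6 8-hydroxy-6-methoxy-3-pentyl-1H-isochromen-1-one; 10 methyl 2-methoxy-6-(2-oxoheptyl)-4-(4,4,5,5-tetramethyl-1,3,2-dioxaborolan-2-yl)benzoate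
Product: 12 gustastatin, via potassium keto carboxylate 11 (not isolated)
Conditions: KOH (1.05 equiv), THF/H2O (4:1), 50 °C; evaporate, dry by MeCN azeotrope; 10 (1.3 equiv), Cu(OTf)2 (2.5 equiv), KF (1.5 equiv), 4 Å MS, MeCN, Ar, 40 °C
Reagents that add atoms: potassium hydroxide, [K+].[OH-]
Why: Proposed new method: ring-opening O-arylation of an enol lactone — hydroxide opens isocoumarin 6 (the peri-phenoxide acting as general base) to keto carboxylate 11, whose carboxyl group is deliberately left unactivated because any acyl activation recloses to 6 and direct phenolysis of 6 is estimated to be about thermoneutral; 11 binds divalent copper through the carboxylate while the ortho hydroxyl stays protonated and hydrogen-bonded in the amine-free medium, fluoride turns boronate 10 into an ate complex that passes its aryl group to copper and caps boron as pinB–F so it cannot sequester the carboxylate, a second Cu(OTf)2 (a strong one-electron oxidant in MeCN, which stabilises monovalent copper) raises the aryl copper carboxylate to trivalent copper, and C(aryl)–O reductive elimination forms the depside bond without oxygen or amine base, sparing the enolisable ketones and the aryl ester; the closest known reaction types are the Chan–Lam oxidative esterification of arylboronic acids and the anaerobic Cu(OTf)2/KF fluorination of aryl boron reagents; no stereocentre is formed.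

**Compound list**
1 | methyl 2,4-dimethoxy-6-methylbenzoate | COC(=O)c1c(C)cc(OC)cc1OC | starting material
2 | N-methoxy-N-methylhexanamide | CCCCCC(=O)N(C)OC | starting material
3 | methyl 2,4-dimethoxy-6-(lithiomethyl)benzoate (benzylic organolithium) | [Li]Cc1cc(OC)cc(OC)c1C(=O)OC | intermediate
4 | methyl 2,4-dimethoxy-6-(2-oxoheptyl)benzoate | CCCCCC(=O)Cc1cc(OC)cc(OC)c1C(=O)OC | intermediate
5 | methyl 2-hydroxy-4-methoxy-6-(2-oxoheptyl)benzoate (phenolic keto ester) | CCCCCC(=O)Cc1cc(OC)cc(O)c1C(=O)OC | intermediate
6 | 8-hydroxy-6-methoxy-3-pentyl-1H-isochromen-1-one | CCCCCC1=Cc2cc(OC)cc(O)c2C(=O)O1 | intermediate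
7 | methyl 2-methoxy-6-methylbenzoate | COC(=O)c1c(C)cccc1OC | starting material
8 | methyl 2-(lithiomethyl)-6-methoxybenzoate (benzylic organolithium) | [Li]Cc1cccc(OC)c1C(=O)OC | intermediate
9 | methyl 2-methoxy-6-(2-oxoheptyl)benzoate | CCCCCC(=O)Cc1cccc(OC)c1C(=O)OC | intermediate
10 | methyl 2-methoxy-6-(2-oxoheptyl)-4-(4,4,5,5-tetramethyl-1,3,2-dioxaborolan-2-yl)benzoate | CCCCCC(=O)Cc1cc(B2OC(C)(C)C(C)(C)O2)cc(OC)c1C(=O)OC | intermediate
11 | potassium 2-hydroxy-4-methoxy-6-(2-oxoheptyl)benzoate (potassium keto carboxylate) | CCCCCC(=O)Cc1cc(OC)cc(O)c1C(=O)[O-].[K+] | intermediate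
12 | gustastatin (3-methoxy-4-(methoxycarbonyl)-5-(2-oxoheptyl)phenyl 2-hydroxy-4-methoxy-6-(2-oxoheptyl)benzoate) | CCCCCC(=O)Cc1cc(OC)cc(O)c1C(=O)Oc1cc(CC(=O)CCCCC)c(C(=O)OC)c(OC)c1 | target

**Totals**
Total step count: 5.
Longest linear sequence: 3 steps (1 → 4 → 6 → 12, or 7 → 9 → 10 → 12).

**Three steps most likely to fail**

Step 5 (the proposed new coupling). The Lewis-acidic copper triflate may reclose 11 to 6 before it is arylated. The aryl group may go to the phenol oxygen instead of the carboxylate. The boronate may be protodeboronated to 9 or fluorinated. On long heating the product may collapse to 6 and the free phenol. Recovered 6 and 9 can be recycled. Fallback with known chemistry, setting out from 10 and 6 and coming back to the route at 12: boronate 10 is bromodeboronated (CuBr2, MeOH/H2O, 80 °C) to methyl 4-bromo-2-methoxy-6-(2-oxoheptyl)benzoate F1. Isocoumarin 6 is opened with aqueous KOH and acidified cold to pH 3–4 to give 2-hydroxy-4-methoxy-6-(2-oxoheptyl)benzoic acid F2, which is used at once. F1 and F2 are then joined by the known nickel/iridium photoredox esterification of aryl bromides with carboxylic acids (NiBr2(dme), 4,4′-di-tert-butyl-2,2′-bipyridine, fac-Ir(ppy)3, tert-butyl(isopropyl)amine, DMF, blue light, 25 °C), in which C–O reductive elimination occurs from trivalent nickel, to give 12.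

Step 4. The pinacolborane formed may reduce the ketone under iridium catalysis, and a minor amount of borylation next to the methoxy group is possible. Fallback setting out from 9 and coming back at 10: the ketone of 9 is masked under non-lactonising conditions (1,2-bis(trimethylsilyloxy)ethane, catalytic Me3SiOTf, CH2Cl2, −78 → −20 °C) as methyl 2-methoxy-6-[(2-pentyl-1,3-dioxolan-2-yl)methyl]benzoate F3. F3 is borylated under the step 4 conditions to methyl 2-methoxy-6-[(2-pentyl-1,3-dioxolan-2-yl)methyl]-4-(4,4,5,5-tetramethyl-1,3,2-dioxaborolan-2-yl)benzoate F4. The ketal is then removed with pyridinium tosylate in wet acetone at 40 °C to give 10.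

Step 2. BCl3 may also attack the 4-methoxy group or the ester, and the lactonisation may stop at 5. Fallback setting out from 4 and coming back at 6: 4 is treated with BBr3 (4 equiv, CH2Cl2, −78 → 23 °C), which cleaves both aryl methyl ethers and lactonises in the same operation to 6,8-dihydroxy-3-pentyl-1H-isochromen-1-one F5. The free 6-hydroxyl of F5 is then methylated alone (MeI 1.05 equiv, K2CO3, acetone, 23 °C), because the 8-hydroxyl is locked in a hydrogen bond to the lactone carbonyl, giving 6.

**Further compounds**
F1 | step 5 | methyl 4-bromo-2-methoxy-6-(2-oxoheptyl)benzoate | CCCCCC(=O)Cc1cc(Br)cc(OC)c1C(=O)OC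
F2 | step 5 | 2-hydroxy-4-methoxy-6-(2-oxoheptyl)benzoic acid | CCCCCC(=O)Cc1cc(OC)cc(O)c1C(=O)O
F3 | step 4 | methyl 2-methoxy-6-[(2-pentyl-1,3-dioxolan-2-yl)methyl]benzoate | CCCCCC1(Cc2cccc(OC)c2C(=O)OC)OCCO1
F4 | step 4 | methyl 2-methoxy-6-[(2-pentyl-1,3-dioxolan-2-yl)methyl]-4-(4,4,5,5-tetramethyl-1,3,2-dioxaborolan-2-yl)benzoate | CCCCCC1(Cc2cc(B3OC(C)(C)C(C)(C)O3)cc(OC)c2C(=O)OC)OCCO1
F5 | step 2 | 6,8-dihydroxy-3-pentyl-1H-isochromen-1-one | CCCCCC1=Cc2cc(O)cc(O)c2C(=O)O1
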